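**Analysis of the target**

The target 23 is a 2H-chromene in which a fully substituted benzene ring (ring A) is fused to a 2,2-dimethylpyran and joined through a two-carbon bridge to a para-hydroxyphenyl ring (ring B). Counting ring A from the ester-bearing carbon, it carries CO2Me at C1, a hydroxyl at C2 (hydrogen-bonded to the ester), a prenyl group at C3, the pyran oxygen O1' at C4, the pyran carbon C4' at C5 and the 2-arylethyl chain at C6. The pyran is completed by the quaternary C2' (two methyl groups) and C3', with the olefin between C3' and C4'. There is no stereocenter, so the problem is one of regiochemistry and functional-group tolerance. The sensitive groups are the prenyl olefin, which closes onto the neighbouring C2 hydroxyl under acid to give a chroman, and the chromene olefin, which tolerates neither acid nor hydrogenation. The two phenols differ in acidity, and the ester is shielded on both sides. The difficulty is that all six positions of ring A carry different groups, so each must be introduced with positional control, and the two olefins exclude hydrogenolysis and strong acid late in the route. The strategy rests on the unit O1'–C2'–C3'–C4' that spans C4 and C5. It is a 2,2-dimethylbenzofuran-3-one enlarged by the single carbon C4', and that furanone is what Friedel–Crafts closure of an O4-tethered 2-methylpropanoic acid gives at C5, the only unsubstituted position once C3 carries the prenyl group.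

**Retrosynthetic reasoning**

Protecting groups, 23 from 22. The last bonds cut are the two O–allyl bonds, so that both phenols travel as allyl ethers. A silyl ether on ring B was rejected because aryl silyl ethers do not survive the carbonate and hydroxide steps that build the O4 side chain. A free C2 hydroxyl was rejected for three reasons. Next to a Lewis acid it is an acid that protonates a diazoalkane (loss of reagent, O-methylation). It can add to the prenyl olefin. It would also compete in the later sulfonylation. Allyl ethers are inert to base, acid, Lewis acid, hydride and sulfonylation, and both should fall together under neutral conditions with zerovalent palladium. A further gain is that the C2 allyloxy group is flanked on both sides and twisted out of conjugation, so it should feed less electron density into the furanone ketone than a coplanar, chelated hydroxyl.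

Olefin, 22 from 20 and 19. The C3'=C4' double bond is traced back to the C3' ketone 19 through the alcohol 20. Because C2' is quaternary, elimination from C3' can only run towards the benzylic C4', so no regiochemical question arises. The stereocenter of 20 is irrelevant.

Key disconnection, 19 from 16 and 17. The bonds C5–C4' and C4'–C3' are cut and C4' is taken out, which leaves the five-membered ketone 16 and the one-carbon donor 17. This is the place to cut because it replaces a chromene annulation on a crowded, hexasubstituted ring by a furanone whose own closure is a standard acylation. The forward reaction has to add 17 to a hindered, donor-conjugated ketone, shift the ring A carbon to the new carbon with loss of nitrogen, and leave the ester, three olefins and two ethers alone.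

Furanone, 16 from 14. The C5–C3' bond is cut, giving the aryloxy acid 14. Closure can only occur at C5 because C3 already carries the prenyl group. This is why prenylation precedes ring closure. Without it, C3 and C5 would compete.

Side chain on O4, 14 from 13, and 13 from 10 and 11. The O4–C2' bond is cut to the phenol 10 and the tertiary bromo ester 11. The non-chelated O4–H is the more acidic and less hindered phenol, so it should react first. The C2 hydroxyl is then capped as its allyl ether in the same flask. The two esters of 13 are distinguished by shielding: the benzoate has two ortho substituents, the aliphatic ester has none.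

Prenyl group, 10 from 8 and 9. The C3–CH2 bond is cut. C-alkylation of the phenoxide of 8 needs the free O4–H, so it has to come before the O4 side chain is attached.

Bibenzyl bridge, 8 from 7, and 7 from 5 and 3. The CH2–CH2 bond of the bridge is cut next to ring A, which leads to the benzylic anion 6 of the protected toluate 5 and the benzylic bromide 3. The methyl group of 4 is thereby used as a nucleophile, and no olefin reduction is needed. The two acetal ethers of 5 are removed with mild acid before any acid-sensitive olefin is on ring A. Ring B carries its allyl ether from the start (3 from 2, 2 from 1).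

**Alternatives that were turned down**

Alternative 1: Ring A is disconnected at C3–C4 and C5–C6 into the fully substituted 2-pyrone A1 and the silyloxyalkyne A2.
- Forward key step: A1 and A2 would undergo a Diels–Alder addition across the pyrone termini, and the bicyclic adduct would expel its lactone bridge to give the arene A3.
- For: five ring A substituents are placed in one convergent step. The prenyl position is fixed by the pyrone and does not depend on C- versus O-alkylation. O4 emerges as a silyl ether distinct from O2. On these two points it is stronger than step 6 of the chosen route.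
- Against: A1 is a push–pull pyrone whose 4-alkoxy group opposes the activating ester, and both reacting termini are substituted. Making A1 would cost about as many steps as the whole precursor 16. A2 is a sensitive reagent. A3 still has hydrogen at C5, so the pyran is not addressed at all, and two acetal ethers would have to be removed with acid from a prenylated chromene.
- Comparison: the chosen strategy takes ring A from an aromatic starting material that already has the ester, both oxygens and the benzylic carbon, and it puts its risk on the pyran, which this alternative leaves open.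

Alternative 2: The chromene is disconnected at aryl–O1', aryl–C4' and O1'–C2' into the aryne precursor A4 and the enal A5.
- Forward key step: fluoride would release the aryne from A4. The carbonyl oxygen of A5 adds, the resulting ortho-quinone methide closes by 6π electrocyclization, and the chromene A6 results.
- For: the chromene is made at the correct oxidation level in one step, against five operations in the chosen route (O-alkylation, acylation, insertion, reduction, elimination). On pyran construction this alternative is clearly stronger. The bromine of A4 also directs the addition.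
- Against: A6 has hydrogen at the positions that must carry the ester and the prenyl group. Its bromide has to become the arylethyl chain by an sp2–sp3 coupling, since hydrogenation is excluded. Two successive ring metalations next to an acid-sensitive chromene are then needed, one of them at the most hindered position. A4 needs several steps, and a final acetal cleavage in acid meets the ortho-prenyl phenol.
- Comparison: the chosen strategy offers a ring A whose substitution is settled before the pyran is touched, with C5 forced as the only site of closure.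

Alternative 3: Ring A is disconnected at C1–C6 and C2–C3 into the enone A7 and the malonate A8.
- Forward key step: Michael addition of A8 to A7 followed by Claisen closure through the prenyl-bearing methylene would give the cyclohexenone ester A9, to be aromatized afterwards.
- For: the materials are cheap, the annulation is a classical one, and the prenyl group sits at C3 by construction. On that point it is stronger than step 6.
- Against: A9 must be dehydrogenated in the presence of a trisubstituted olefin, which conflicts with the usual halogen-based aromatization. A7 requires an aldol condensation at the methyl side of an unsymmetrical ketone. After aromatization the product is only the analogue of 10, so the route would then continue exactly as the chosen one.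
- Comparison: it would replace steps 3 to 6 by a sequence of similar length with a new chemoselectivity problem, and it contributes nothing to the pyran. The chosen strategy keeps the aromatic ring intact and meets the prenylation problem with a Claisen fallback.

Key step: step 10

Remark on the chemistry: 18, 20 and 21 each carry one stereocenter and would form as racemates. These centers are removed in steps 10 and 12, so no stereocontrol is planned.

**Route**

Step 1
Reactants: 1 4-(hydroxymethyl)phenol
Product: 2 [4-(prop-2-enyloxy)phenyl]methanol
Conditions: allyl bromide, K2CO3, acetone, reflux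
Reagents that add atoms: allyl bromide, C=CCBr
Why: Williamson ether synthesis; K2CO3 deprotonates only the phenol, so the benzylic alcohol should stay free.

Step 2
Reactants: 2 [4-(prop-2-enyloxy)phenyl]methanol
Product: 3 1-(bromomethyl)-4-(prop-2-enyloxy)benzene
Conditions: PBr3, Et2O, 0 °C
Reagents that add atoms: phosphorus tribromide, BrP(Br)Br
Why: Conversion of a benzylic alcohol into the bromide through its phosphite ester and SN2 attack of bromide; the para-alkoxybenzyl bromide ionizes easily and should be used at once.

Step 3
Reactants: 4 methyl 2,4-dihydroxy-6-methylbenzoate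
Product: 5 methyl 2,4-bis(methoxymethoxy)-6-methylbenzoate
Conditions: NaH, MOMCl, THF/DMF, 0 °C to rt
Reagents that add atoms: chloromethyl methyl ether, COCCl
Why: O-Alkylation of both sodium phenoxides by the α-chloro ether (Williamson type); NaH is used because the chelated C2 hydroxyl is sluggish with amine bases, and the acetal ethers are inert to the amide base of step 4.

Step 4
Reactants: 5 methyl 2,4-bis(methoxymethoxy)-6-methylbenzoate; 3 1-(bromomethyl)-4-(prop-2-enyloxy)benzene
Product: 7 methyl 2,4-bis(methoxymethoxy)-6-{2-[4-(prop-2-enyloxy)phenyl]ethyl}benzoate, via benzylic lithium reagent 6 (not isolated)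
Conditions: LiN(i-Pr)2, THF, −78 °C; then 3, −78 to −20 °C
Reagents that add atoms: none
Why: Lateral lithiation of an ortho-toluate gives a benzylic anion stabilized by the ester as an extended enolate, and SN2 alkylation with the reactive benzylic bromide forms the bridge C–C bond; low temperature and the doubly ortho-substituted ester should hold back self-condensation.

Step 5
Reactants: 7 methyl 2,4-bis(methoxymethoxy)-6-{2-[4-(prop-2-enyloxy)phenyl]ethyl}benzoate
Product: 8 methyl 2,4-dihydroxy-6-{2-[4-(prop-2-enyloxy)phenyl]ethyl}benzoate
Conditions: HCl (3 M aq.), MeOH, 50 °C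
Reagents that add atoms: none
Why: Acid-catalysed acetal exchange with methanol removes both methoxymethyl groups; the allyl ether and the ester are stable, and no acid-sensitive olefin is yet on ring A.

Step 6
Reactants: 8 methyl 2,4-dihydroxy-6-{2-[4-(prop-2-enyloxy)phenyl]ethyl}benzoate; 9 1-bromo-3-methylbut-2-ene
Product: 10 methyl 2,4-dihydroxy-3-(3-methylbut-2-enyl)-6-{2-[4-(prop-2-enyloxy)phenyl]ethyl}benzoate
Conditions: NaH (1 equiv), toluene, 0 °C; then 9, 0 °C to rt
Reagents that add atoms: none
Why: C-Alkylation of a sodium phenoxide as a tight ion pair in a non-polar solvent, which shields oxygen and directs the allylic bromide to the ortho carbon; C3 lies ortho to the O4 phenoxide between the two oxygens and is less crowded than C5, so it should be the main site, with the O4 ether and the C5 isomer to be separated.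

Step 7
Reactants: 10 methyl 2,4-dihydroxy-3-(3-methylbut-2-enyl)-6-{2-[4-(prop-2-enyloxy)phenyl]ethyl}benzoate; 11 ethyl 2-bromo-2-methylpropanoate
Product: 13 methyl 4-[(1-ethoxy-2-methyl-1-oxopropan-2-yl)oxy]-3-(3-methylbut-2-enyl)-2-(prop-2-enyloxy)-6-{2-[4-(prop-2-enyloxy)phenyl]ethyl}benzoate, via O4-alkylated phenol 12 (not isolated)
Conditions: Cs2CO3, 11, DMF, 60 °C; then allyl bromide, 50 °C
Reagents that add atoms: allyl bromide, C=CCBr
Why: Two Williamson-type alkylations in sequence; the tertiary α-bromo ester should react only with the non-chelated, more acidic O4 phenoxide, and the primary allylic bromide added afterwards alkylates the hindered, chelated C2 phenoxide that the tertiary bromide cannot reach.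

Step 8
Reactants: 13 methyl 4-[(1-ethoxy-2-methyl-1-oxopropan-2-yl)oxy]-3-(3-methylbut-2-enyl)-2-(prop-2-enyloxy)-6-{2-[4-(prop-2-enyloxy)phenyl]ethyl}benzoate
Product: 14 2-[4-(methoxycarbonyl)-2-(3-methylbut-2-enyl)-3-(prop-2-enyloxy)-5-{2-[4-(prop-2-enyloxy)phenyl]ethyl}phenoxy]-2-methylpropanoic acid
Conditions: LiOH·H2O, THF/MeOH/H2O, rt to 40 °C; then 1 M HCl to pH 3, 0 °C
Reagents that add atoms: lithium hydroxide, [Li+].[OH-]
Why: Saponification by acyl–oxygen cleavage; the methyl benzoate is shielded by two ortho substituents and twisted out of the ring plane, so hydroxide should attack only the aliphatic ethyl ester.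

Step 9
Reactants: 14 2-[4-(methoxycarbonyl)-2-(3-methylbut-2-enyl)-3-(prop-2-enyloxy)-5-{2-[4-(prop-2-enyloxy)phenyl]ethyl}phenoxy]-2-methylpropanoic acid
Product: 16 methyl 2,2-dimethyl-7-(3-methylbut-2-enyl)-3-oxo-6-(prop-2-enyloxy)-4-{2-[4-(prop-2-enyloxy)phenyl]ethyl}-2,3-dihydro-1-benzofuran-5-carboxylate, via mixed trifluoroacetic anhydride 15 (not isolated)
Conditions: (CF3CO)2O, CH2Cl2, 0 °C to rt; aq. NaHCO3
Reagents that add atoms: none
Why: Intramolecular Friedel–Crafts acylation through the mixed anhydride at C5, the only unsubstituted ring A position, which is ortho to the tether oxygen, para to the C2 ether and ortho to the alkyl chain; the mixed anhydride avoids a free tertiary α-aryloxy acyl cation that could lose CO, the geminal methyl groups favour closure, and with no free hydroxyl beside the prenyl group the acid cannot close a chroman.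

Step 10
Reactants: 16 methyl 2,2-dimethyl-7-(3-methylbut-2-enyl)-3-oxo-6-(prop-2-enyloxy)-4-{2-[4-(prop-2-enyloxy)phenyl]ethyl}-2,3-dihydro-1-benzofuran-5-carboxylate; 17 (trimethylsilyl)diazomethane
Product: 19 methyl 2,2-dimethyl-8-(3-methylbut-2-enyl)-3-oxo-7-(prop-2-enyloxy)-5-{2-[4-(prop-2-enyloxy)phenyl]ethyl}-3,4-dihydro-2H-chromene-6-carboxylate, via 4-silyl chromanone 18 (not isolated)
Conditions: 17 (2 M in hexanes), BF3·OEt2, CH2Cl2, −78 to −20 °C; aq. NaHCO3, then 1 M HCl, THF, 0 °C
Reagents that add atoms: none
Why: Proposed new method: BF3 binds the ketone oxygen of 16, the most Lewis-basic carbonyl because it is conjugated with the ring oxygen, and the nucleophilic diazo carbon of 17 adds to the activated carbonyl carbon to give a β-diazonium alkoxide. The electron-rich ring A carbon C5 then shifts from the carbinol carbon to the diazo carbon as N2 leaves (a Tiffeneau–Demjanov-type 1,2-shift), which makes the C5–C4' and C4'–C3' bonds and gives 18; aqueous acid on work-up replaces silicon at C4' by hydrogen. The closest known reaction type is the Lewis-acid-promoted homologation of cyclic aryl ketones with (trimethylsilyl)diazomethane, for example 1-indanones to 2-tetralones; it has not been shown on 2,2-dialkylbenzofuran-3-ones, whose ketone is a hindered vinylogous ester. The six-membered pyranone ring is not closed by a cyclization but arises by enlargement of the furanone ring through this 1,2-aryl shift. No stereocenter remains, since the silyl-bearing C4' of 18 is racemic and becomes CH2 in 19. The step needs chemoselectivity: the doubly ortho-substituted ester is less basic and is not attacked by diazoalkanes, both phenols are capped so that no acidic hydroxyl protonates 17 or adds to the prenyl olefin, and the bulky silyl group beside the new ketone, whose other neighbour is the quaternary C2', should stop a second insertion. Which bond migrates is not critical, because shift of the C2' carbon would give the isomeric 4-chromanone, which converges on the same C3'–C4' olefin after reduction and elimination. The real risk is that the donor-conjugated, hindered ketone does not add 17 at temperatures at which the diazoalkane survives the Lewis acid.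

Step 11
Reactants: 19 methyl 2,2-dimethyl-8-(3-methylbut-2-enyl)-3-oxo-7-(prop-2-enyloxy)-5-{2-[4-(prop-2-enyloxy)phenyl]ethyl}-3,4-dihydro-2H-chromene-6-carboxylate
Product: 20 racemic methyl 3-hydroxy-2,2-dimethyl-8-(3-methylbut-2-enyl)-7-(prop-2-enyloxy)-5-{2-[4-(prop-2-enyloxy)phenyl]ethyl}-3,4-dihydro-2H-chromene-6-carboxylate
Conditions: NaBH4, MeOH/THF, 0 °C (crude 19 used directly)
Reagents that add atoms: none
Why: Borohydride reduction of the non-conjugated ketone; the hindered ester and the olefins are not touched, the new C3' center forms without control as a racemate and is removed in step 12, and the air-sensitive benzylic ketone 19 is not stored.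

Step 12
Reactants: 20 racemic methyl 3-hydroxy-2,2-dimethyl-8-(3-methylbut-2-enyl)-7-(prop-2-enyloxy)-5-{2-[4-(prop-2-enyloxy)phenyl]ethyl}-3,4-dihydro-2H-chromene-6-carboxylate
Product: 22 methyl 2,2-dimethyl-8-(3-methylbut-2-enyl)-7-(prop-2-enyloxy)-5-{2-[4-(prop-2-enyloxy)phenyl]ethyl}-2H-chromene-6-carboxylate, via secondary mesylate 21 (not isolated)
Conditions: MsCl, Et3N, CH2Cl2, 0 °C; then DBU, toluene, 90 °C
Reagents that add atoms: none
Why: Sulfonylation of the alcohol through the sulfene, then E2 elimination with a non-nucleophilic amidine base; the only β-hydrogens are the benzylic ones at C4' because C2' is quaternary, so a single olefin conjugated with ring A should form.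

Step 13
Reactants: 22 methyl 2,2-dimethyl-8-(3-methylbut-2-enyl)-7-(prop-2-enyloxy)-5-{2-[4-(prop-2-enyloxy)phenyl]ethyl}-2H-chromene-6-carboxylate
Product: 23 methyl 7-hydroxy-5-[2-(4-hydroxyphenyl)ethyl]-2,2-dimethyl-8-(3-methylbut-2-enyl)-2H-chromene-6-carboxylate
Conditions: Pd(PPh3)4 (cat.), morpholine, THF, rt
Reagents that add atoms: none
Why: Tsuji–Trost-type deallylation; zerovalent palladium ionizes both aryl allyl ethers to π-allyl palladium and phenoxide, and morpholine traps the allyl group; the neutral conditions at room temperature leave the chromene olefin, the C-bound prenyl group and the ester alone.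

**Compound list**

1 | 4-(hydroxymethyl)phenol | OCc1ccc(O)cc1 | starting material
2 | [4-(prop-2-enyloxy)phenyl]methanol | OCc1ccc(OCC=C)cc1 | intermediate
3 | 1-(bromomethyl)-4-(prop-2-enyloxy)benzene | BrCc1ccc(OCC=C)cc1 | intermediate
4 | methyl 2,4-dihydroxy-6-methylbenzoate | COC(=O)c1c(C)cc(O)cc1O | starting material
5 | methyl 2,4-bis(methoxymethoxy)-6-methylbenzoate | COC(=O)c1c(C)cc(OCOC)cc1OCOC | intermediate
6 | methyl 2-(lithiomethyl)-4,6-bis(methoxymethoxy)benzoate | COC(=O)c1c(C[Li])cc(OCOC)cc1OCOC | intermediate
7 | methyl 2,4-bis(methoxymethoxy)-6-{2-[4-(prop-2-enyloxy)phenyl]ethyl}benzoate | COC(=O)c1c(CCc2ccc(OCC=C)cc2)cc(OCOC)cc1OCOC | intermediate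
8 | methyl 2,4-dihydroxy-6-{2-[4-(prop-2-enyloxy)phenyl]ethyl}benzoate | COC(=O)c1c(CCc2ccc(OCC=C)cc2)cc(O)cc1O | intermediate
9 | 1-bromo-3-methylbut-2-ene | CC(C)=CCBr | starting material
10 | methyl 2,4-dihydroxy-3-(3-methylbut-2-enyl)-6-{2-[4-(prop-2-enyloxy)phenyl]ethyl}benzoate | COC(=O)c1c(CCc2ccc(OCC=C)cc2)cc(O)c(CC=C(C)C)c1O | intermediate
11 | ethyl 2-bromo-2-methylpropanoate | CCOC(=O)C(C)(C)Br | starting material
12 | methyl 4-[(1-ethoxy-2-methyl-1-oxopropan-2-yl)oxy]-2-hydroxy-3-(3-methylbut-2-enyl)-6-{2-[4-(prop-2-enyloxy)phenyl]ethyl}benzoate | COC(=O)c1c(CCc2ccc(OCC=C)cc2)cc(OC(C)(C)C(=O)OCC)c(CC=C(C)C)c1O | intermediate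
13 | methyl 4-[(1-ethoxy-2-methyl-1-oxopropan-2-yl)oxy]-3-(3-methylbut-2-enyl)-2-(prop-2-enyloxy)-6-{2-[4-(prop-2-enyloxy)phenyl]ethyl}benzoate | COC(=O)c1c(CCc2ccc(OCC=C)cc2)cc(OC(C)(C)C(=O)OCC)c(CC=C(C)C)c1OCC=C | intermediate
14 | 2-[4-(methoxycarbonyl)-2-(3-methylbut-2-enyl)-3-(prop-2-enyloxy)-5-{2-[4-(prop-2-enyloxy)phenyl]ethyl}phenoxy]-2-methylpropanoic acid | COC(=O)c1c(CCc2ccc(OCC=C)cc2)cc(OC(C)(C)C(=O)O)c(CC=C(C)C)c1OCC=C | intermediate
15 | mixed anhydride of 14 with trifluoroacetic acid | COC(=O)c1c(CCc2ccc(OCC=C)cc2)cc(OC(C)(C)C(=O)OC(=O)C(F)(F)F)c(CC=C(C)C)c1OCC=C | intermediate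
16 | methyl 2,2-dimethyl-7-(3-methylbut-2-enyl)-3-oxo-6-(prop-2-enyloxy)-4-{2-[4-(prop-2-enyloxy)phenyl]ethyl}-2,3-dihydro-1-benzofuran-5-carboxylate | COC(=O)c1c(OCC=C)c(CC=C(C)C)c2OC(C)(C)C(=O)c2c1CCc1ccc(OCC=C)cc1 | intermediate
17 | (trimethylsilyl)diazomethane | C[Si](C)(C)C=[N+]=[N-] | starting material
18 | methyl 2,2-dimethyl-8-(3-methylbut-2-enyl)-3-oxo-7-(prop-2-enyloxy)-5-{2-[4-(prop-2-enyloxy)phenyl]ethyl}-4-(trimethylsilyl)-3,4-dihydro-2H-chromene-6-carboxylate (racemic; one enantiomer drawn) | COC(=O)c1c(OCC=C)c(CC=C(C)C)c2OC(C)(C)C(=O)[C@H]([Si](C)(C)C)c2c1CCc1ccc(OCC=C)cc1 | intermediate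
19 | methyl 2,2-dimethyl-8-(3-methylbut-2-enyl)-3-oxo-7-(prop-2-enyloxy)-5-{2-[4-(prop-2-enyloxy)phenyl]ethyl}-3,4-dihydro-2H-chromene-6-carboxylate | COC(=O)c1c(OCC=C)c(CC=C(C)C)c2OC(C)(C)C(=O)Cc2c1CCc1ccc(OCC=C)cc1 | intermediate
20 | methyl 3-hydroxy-2,2-dimethyl-8-(3-methylbut-2-enyl)-7-(prop-2-enyloxy)-5-{2-[4-(prop-2-enyloxy)phenyl]ethyl}-3,4-dihydro-2H-chromene-6-carboxylate (racemic; one enantiomer drawn) | COC(=O)c1c(OCC=C)c(CC=C(C)C)c2OC(C)(C)[C@H](O)Cc2c1CCc1ccc(OCC=C)cc1 | intermediate
21 | methyl 2,2-dimethyl-8-(3-methylbut-2-enyl)-3-(methylsulfonyloxy)-7-(prop-2-enyloxy)-5-{2-[4-(prop-2-enyloxy)phenyl]ethyl}-3,4-dihydro-2H-chromene-6-carboxylate (racemic; one enantiomer drawn) | COC(=O)c1c(OCC=C)c(CC=C(C)C)c2OC(C)(C)[C@H](OS(C)(=O)=O)Cc2c1CCc1ccc(OCC=C)cc1 | intermediate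
22 | methyl 2,2-dimethyl-8-(3-methylbut-2-enyl)-7-(prop-2-enyloxy)-5-{2-[4-(prop-2-enyloxy)phenyl]ethyl}-2H-chromene-6-carboxylate | COC(=O)c1c(OCC=C)c(CC=C(C)C)c2OC(C)(C)C=Cc2c1CCc1ccc(OCC=C)cc1 | intermediate
23 | methyl 7-hydroxy-5-[2-(4-hydroxyphenyl)ethyl]-2,2-dimethyl-8-(3-methylbut-2-enyl)-2H-chromene-6-carboxylate | COC(=O)c1c(O)c(CC=C(C)C)c2c(c1CCc1ccc(O)cc1)C=CC(C)(C)O2 | target

**Step count and uncertain steps**

Total step count: 13. Longest linear sequence: 12 steps (steps 1, 2 and 4 to 13).

Step 10 (key step). The most likely failure is that addition to the hindered, donor-conjugated ketone is too slow, so that the diazoalkane is consumed by the Lewis acid and 16 is recovered. Ionization of the prenyl olefin by the Lewis acid is a second possibility. The fallback builds the chromene by known phenol chemistry and sets out from 10. Condensation of 10 with 3-methylbut-2-enal A5 (ethylenediammonium diacetate, toluene, reflux) should proceed at C5, the only free carbon ortho to a hydroxyl, through the ortho-quinone methide and 6π electrocyclization. It would give methyl 7-hydroxy-2,2-dimethyl-8-(3-methylbut-2-enyl)-5-{2-[4-(prop-2-enyloxy)phenyl]ethyl}-2H-chromene-6-carboxylate F1. Deallylation of F1 under the conditions of step 13 comes back to the route at 23.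

Step 6. Poor site selectivity is the likely problem, because the phenoxide can react at O4, C3 or C5 and can take up a second prenyl group. The fallback sets out from 8. O4 alkylation with 3-chloro-3-methylbut-1-yne (K2CO3, KI, CuI, acetone) would give methyl 2-hydroxy-4-[(2-methylbut-3-yn-2-yl)oxy]-6-{2-[4-(prop-2-enyloxy)phenyl]ethyl}benzoate F2. Semihydrogenation over Pd/CaCO3 poisoned with Pb(OAc)2 and quinoline would give methyl 2-hydroxy-4-[(2-methylbut-3-en-2-yl)oxy]-6-{2-[4-(prop-2-enyloxy)phenyl]ethyl}benzoate F3. Heating F3 (about 120 °C, well below the temperature at which the ring B allyl ether rearranges) should bring about an aromatic Claisen rearrangement to C3, the position favoured by the bond fixation of the chelated hydroxy ester. This delivers the prenyl group with allylic inversion and comes back to the route at 10.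

Step 7. Substitution at the tertiary bromide next to an ortho-prenyl group may be slow, so that dehydrobromination of 11 outruns ether formation. The fallback sets out from 10 and uses a Bargellini reaction (1,1,1-trichloro-2-methylpropan-2-ol, powdered NaOH, acetone, 0 °C to rt), in which the phenoxide opens a dichloroepoxide at its tertiary carbon. It would give 2-[3-hydroxy-4-(methoxycarbonyl)-2-(3-methylbut-2-enyl)-5-{2-[4-(prop-2-enyloxy)phenyl]ethyl}phenoxy]-2-methylpropanoic acid F4. Closure with (CF3CO)2O as in step 9 would give methyl 6-hydroxy-2,2-dimethyl-7-(3-methylbut-2-enyl)-3-oxo-4-{2-[4-(prop-2-enyloxy)phenyl]ethyl}-2,3-dihydro-1-benzofuran-5-carboxylate F5. Allylation of F5 (allyl bromide, Cs2CO3, DMF) comes back to the route at 16.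

Step 9. If closure of the five-membered ketone at the crowded C5 is slow, the prenyl olefin may be lost to addition of trifluoroacetic acid or to acylation by the mixed anhydride, or the acyl cation may fragment with loss of CO. The fallback moves the closure to an anionic manifold and sets out from 13. Bromination at C5, the only free ring A position (N-bromosuccinimide, MeCN, 0 °C), would give methyl 3-bromo-4-[(1-ethoxy-2-methyl-1-oxopropan-2-yl)oxy]-5-(3-methylbut-2-enyl)-6-(prop-2-enyloxy)-2-{2-[4-(prop-2-enyloxy)phenyl]ethyl}benzoate F6. Bromine–lithium exchange (n-BuLi, THF, −95 °C) and Parham cyclization of the aryllithium onto the neighbouring ethyl ester come back to the route at 16.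

Step 12. The E2 reaction at a neopentyl-type secondary mesylate may fail, either by not reacting or by ionizing with a 1,2-methyl shift from C2'. The fallback avoids the alcohol and sets out from 19. Enolization, possible only towards C4' (KN(SiMe3)2, N-phenylbis(trifluoromethanesulfonimide), THF, −78 °C), would give methyl 2,2-dimethyl-8-(3-methylbut-2-enyl)-7-(prop-2-enyloxy)-5-{2-[4-(prop-2-enyloxy)phenyl]ethyl}-3-(trifluoromethylsulfonyloxy)-2H-chromene-6-carboxylate F7. Reduction with Pd(OAc)2, PPh3, HCO2H and Bu3N in DMF at 60 °C should replace the triflate by hydrogen. The same zerovalent palladium and formate should also cleave both allyl ethers, so the fallback comes back to the route at 23.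

**Further compounds**

F1 | step 10 | methyl 7-hydroxy-2,2-dimethyl-8-(3-methylbut-2-enyl)-5-{2-[4-(prop-2-enyloxy)phenyl]ethyl}-2H-chromene-6-carboxylate | COC(=O)c1c(O)c(CC=C(C)C)c2OC(C)(C)C=Cc2c1CCc1ccc(OCC=C)cc1
F2 | step 6 | methyl 2-hydroxy-4-[(2-methylbut-3-yn-2-yl)oxy]-6-{2-[4-(prop-2-enyloxy)phenyl]ethyl}benzoate | COC(=O)c1c(CCc2ccc(OCC=C)cc2)cc(OC(C)(C)C#C)cc1O
F3 | step 6 | methyl 2-hydroxy-4-[(2-methylbut-3-en-2-yl)oxy]-6-{2-[4-(prop-2-enyloxy)phenyl]ethyl}benzoate | COC(=O)c1c(CCc2ccc(OCC=C)cc2)cc(OC(C)(C)C=C)cc1O
F4 | step 7 | 2-[3-hydroxy-4-(methoxycarbonyl)-2-(3-methylbut-2-enyl)-5-{2-[4-(prop-2-enyloxy)phenyl]ethyl}phenoxy]-2-methylpropanoic acid | COC(=O)c1c(CCc2ccc(OCC=C)cc2)cc(OC(C)(C)C(=O)O)c(CC=C(C)C)c1O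
F5 | step 7 | methyl 6-hydroxy-2,2-dimethyl-7-(3-methylbut-2-enyl)-3-oxo-4-{2-[4-(prop-2-enyloxy)phenyl]ethyl}-2,3-dihydro-1-benzofuran-5-carboxylate | COC(=O)c1c(O)c(CC=C(C)C)c2OC(C)(C)C(=O)c2c1CCc1ccc(OCC=C)cc1
F6 | step 9 | methyl 3-bromo-4-[(1-ethoxy-2-methyl-1-oxopropan-2-yl)oxy]-5-(3-methylbut-2-enyl)-6-(prop-2-enyloxy)-2-{2-[4-(prop-2-enyloxy)phenyl]ethyl}benzoate | COC(=O)c1c(CCc2ccc(OCC=C)cc2)c(Br)c(OC(C)(C)C(=O)OCC)c(CC=C(C)C)c1OCC=C
F7 | step 12 | methyl 2,2-dimethyl-8-(3-methylbut-2-enyl)-7-(prop-2-enyloxy)-5-{2-[4-(prop-2-enyloxy)phenyl]ethyl}-3-(trifluoromethylsulfonyloxy)-2H-chromene-6-carboxylate | COC(=O)c1c(OCC=C)c(CC=C(C)C)c2OC(C)(C)C(OS(=O)(=O)C(F)(F)F)=Cc2c1CCc1ccc(OCC=C)cc1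
A1 | alternative 1 | methyl 4-(methoxymethoxy)-6-{2-[4-(methoxymethoxy)phenyl]ethyl}-3-(3-methylbut-2-enyl)-2-oxo-2H-pyran-5-carboxylate | O=C1OC(CCc2ccc(OCOC)cc2)=C(C(=O)OC)C(OCOC)=C1CC=C(C)C
A2 | alternative 1 | (triisopropylsilyloxy)ethyne | C#CO[Si](C(C)C)(C(C)C)C(C)C
A3 | alternative 1 | methyl 2-(methoxymethoxy)-6-{2-[4-(methoxymethoxy)phenyl]ethyl}-3-(3-methylbut-2-enyl)-4-(triisopropylsilyloxy)benzoate | COC(=O)c1c(OCOC)c(CC=C(C)C)c(O[Si](C(C)C)(C(C)C)C(C)C)cc1CCc1ccc(OCOC)cc1
A4 | alternative 2 | 2-bromo-4-(methoxymethoxy)-6-(trimethylsilyl)phenyl trifluoromethanesulfonate | COCOc1cc(Br)c(OS(=O)(=O)C(F)(F)F)c([Si](C)(C)C)c1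
A5 | alternative 2 | 3-methylbut-2-enal | CC(C)=CC=O
A6 | alternative 2 | 5-bromo-7-(methoxymethoxy)-2,2-dimethyl-2H-chromene | COCOc1cc(Br)c2C=CC(C)(C)Oc2c1
A7 | alternative 3 | (3E)-1-[4-(methoxymethoxy)phenyl]-9-methyldeca-3,8-dien-5-one | COCOc1ccc(CC/C=C/C(=O)CCC=C(C)C)cc1
A8 | alternative 3 | dimethyl propanedioate | COC(=O)CC(=O)OC
A9 | alternative 3 | methyl trans-2-hydroxy-6-{2-[4-(methoxymethoxy)phenyl]ethyl}-3-(3-methylbut-2-enyl)-4-oxocyclohex-2-ene-1-carboxylate (racemic; one enantiomer drawn) | COC(=O)[C@H]1[C@H](CCc2ccc(OCOC)cc2)CC(=O)C(CC=C(C)C)=C1O
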